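The ring-fusion outcome of the key cycloaddition (step 4) and the facial sense of the catalyst in step 3 are predictions from models, not established results.

**Strategy**

Everything rests on disconnecting ring A at C1–C2 and ring B at C5–C10, the retron being the Δ3-cyclohexene that later carries the 3α,4α-diol. The key step exploits the 1,3-relationship in ring B between the C8 oxygen and the angular carbon C14 on C10: tied together as an α-methylene-γ-butyrolactone, they activate the C1=C10 dienophile and relay the one catalyst-set stereocenter (C8). The precursor is a monocyclic lactone bearing a 3-sulfolene on a two-carbon arm; heating expels SO2 and the unmasked (E)-diene cyclises in an intramolecular Diels–Alder reaction that closes ring A through C1–C2 and ring B through C5–C10 and sets C10 and C5 in one operation.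

Key step: step 4

Remark on locants: eudesmane numbering is used for the target and for the corresponding atoms of all intermediates. Ring A is C1–C5 plus C10, ring B is C5–C10, C14 is the carbon on C10, C15 the methyl on C4, and C11–C13 the side chain on C7. β is the face of C14, α the opposite face.

Assumption: in step 3 the ligand antipode that sends the allyl group to the Re face of aldehyde 4 is used; which antipode that is follows from the ligand's established facial sense with aliphatic aldehydes and is not fixed here. Both antipodes are accessible.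

**Route**

Step 1
Reactants: 1 3-methyl-2,5-dihydrothiophene 1,1-dioxide (3-methyl-3-sulfolene); 2 2-(2-iodoethyl)-1,3-dioxolane
Product: 3 2-[2-(1,3-dioxolan-2-yl)ethyl]-3-methyl-2,5-dihydrothiophene 1,1-dioxide (racemic)
Conditions: LiN(SiMe3)2 (1.1 equiv) added to 1 and 2 (2 equiv), THF/HMPA, −78 °C
Reagents that add atoms: none
Why: Sulfolene α-alkylation: the base removes the proton at the sulfolene carbon next to the methyl-bearing carbon (allyl anion with the methyl on its central carbon), and trapping in situ by the primary iodide at −78 °C should outrun ring opening of the anion; the new center is racemic and is destroyed in step 4.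

Step 2
Reactants: 3 2-[2-(1,3-dioxolan-2-yl)ethyl]-3-methyl-2,5-dihydrothiophene 1,1-dioxide
Product: 4 3-(3-methyl-1,1-dioxo-2,5-dihydrothiophen-2-yl)propanal (racemic)
Conditions: 2 M HCl, THF, 25 °C
Reagents that add atoms: water O
Why: Acid-catalysed acetal hydrolysis, to which the sulfolene is inert at room temperature, should unmask the C8 aldehyde.

Step 3
Reactants: 4 3-(3-methyl-1,1-dioxo-2,5-dihydrothiophen-2-yl)propanal; 5 ethyl 2-(bromomethyl)prop-2-enoate
Product: 8 (5S)-3-methylidene-5-[2-(3-methyl-1,1-dioxo-2,5-dihydrothiophen-2-yl)ethyl]oxolan-2-one (both epimers at the sulfolene carbon), via silyl ether 6 (not isolated), via hydroxy ester 7 (not isolated)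
Conditions: CrCl2 (10 mol %), chiral 3,6-di-tert-butyl-1,8-bis(4-isopropyl-4,5-dihydrooxazol-2-yl)-9H-carbazole (12 mol %), Mn powder, i-Pr2NEt (cat.), Me3SiCl, THF, 25 °C; then 1 M HCl, THF, 25 °C
Reagents that add atoms: none
Why: Catalytic asymmetric Nozaki–Hiyama–Kishi-type 2-(alkoxycarbonyl)allylation: the ligand-bound allylchromium should add to the Re face of the aldehyde and set C8 as (S), Mn and Me3SiCl turn the catalyst over, and the acidic work-up desilylates and lactonises the γ-hydroxy ester.

Step 4
Reactants: 8 (5S)-3-methylidene-5-[2-(3-methyl-1,1-dioxo-2,5-dihydrothiophen-2-yl)ethyl]oxolan-2-one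
Product: 10 tricyclic lactone 11,12,13-trinoreudesm-3-en-14,8β-olide (5α-H; trans-fused), via triene lactone 9 (not isolated)
Conditions: xylenes (0.01 M), BHT (cat.), 140 °C, slow N2 purge
Reagents that add atoms: none
Why: Heating should cause cheletropic loss of SO2 from the sulfolene (disrotatory, alkyl group outward) to give the (E)-diene 9, which then undergoes a concerted, asynchronous type 1 intramolecular Diels–Alder reaction with the α-methylene lactone. The closest known reaction type is the thermal cycloaddition of ester-activated 1,7,9-decatrienes released from sulfolenes. Ring A closes in the cycloaddition itself by suprafacial bonding of the diene terminus C2 to the methylene carbon C1, and ring B closes at the same time as the tether ring through C5–C10 (six-membered, chair-like, bridged by the lactone). C10 is controlled by C8: the C7–C6 tether holds the diene on the lactone face that carries C7, so the new C10–C5 bond must be cis to C8–C7. C5 is controlled by the endo orientation of the lactone carbonyl, which places C4 equatorial on the forming chair of ring B and gives the trans ring fusion. The step needs endo over exo selectivity and cycloaddition over polymerisation; the shorter tether path and secondary overlap with the carbonyl should favour the endo mode, and high dilution with BHT suppresses intermolecular reaction.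

Step 5
Reactants: 10 tricyclic lactone 11,12,13-trinoreudesm-3-en-14,8β-olide
Product: 11 lactol 8β,14-epoxy-11,12,13-trinoreudesm-3-en-14-ol (anomer mixture)
Conditions: i-Bu2AlH (1.1 equiv), CH2Cl2, −78 °C; aqueous potassium sodium tartrate work-up
Reagents that add atoms: none
Why: Partial reduction of a lactone with i-Bu2AlH at −78 °C should stop at the bridged lactol because the tetrahedral aluminium hemiacetal persists at low temperature; the anomeric center is inconsequential.

Step 6
Reactants: 11 lactol 8β,14-epoxy-11,12,13-trinoreudesm-3-en-14-ol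
Product: 13 alcohol 11,12,13-trinoreudesm-3-en-8β-ol, via hydrazone 12 (not isolated)
Conditions: N2H4·H2O, diethylene glycol, 130 °C; then KOH, 200 °C
Reagents that add atoms: none
Why: Wolff–Kishner reduction (Huang–Minlon conditions) of the lactol through its open hydroxy aldehyde form should turn the angular C14 carbonyl carbon into the C10 methyl group and free the 8β-hydroxyl without touching a stereocenter.

Step 7
Reactants: 13 alcohol 11,12,13-trinoreudesm-3-en-8β-ol
Product: 14 ketone 11,12,13-trinoreudesm-3-en-8-one [(4aR,8aR)-5,8a-dimethyl-3,4,4a,7,8,8a-hexahydronaphthalen-2(1H)-one]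
Conditions: Dess–Martin periodinane, CH2Cl2, 25 °C
Reagents that add atoms: none
Why: Dess–Martin oxidation of the secondary alcohol should give the C8 ketone under neutral conditions that leave the trisubstituted alkene untouched.

Step 8
Reactants: 14 ketone 11,12,13-trinoreudesm-3-en-8-one
Product: 15 7-(phenylselanyl)-11,12,13-trinoreudesm-3-en-8-one (C7 epimers)
Conditions: LiN(i-Pr)2 (1.1 equiv), THF, −78 °C; PhSeCl (1.05 equiv), −78 °C
Reagents that add atoms: phenylselenenyl chloride Cl[Se]c1ccccc1
Why: α-Selenenylation of a ketone enolate: kinetic deprotonation should occur at C7 because C9 is neopentyl (next to quaternary C10), and the C7 configuration is irrelevant since this carbon becomes sp2.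

Step 9
Reactants: 15 7-(phenylselanyl)-11,12,13-trinoreudesm-3-en-8-one
Product: 18 11-hydroxyeudesma-3,6-dien-8-one, via seleno aldol 16 (not isolated), via selenoxide 17 (not isolated)
Conditions: LiN(i-Pr)2 (1.2 equiv), THF, −78 °C; acetone; AcOH; then mCPBA (1.0 equiv), −78 °C to 0 °C
Reagents that add atoms: acetone CC(C)=O
Why: Seleno-aldol addition followed by selenoxide syn-elimination: the selenium-stabilised C7 enolate should add to acetone, mCPBA oxidises selenium selectively at −78 °C, and the selenoxide can eliminate only towards C6 (C11 carries no hydrogen), which gives the α-(hydroxyalkyl) enone.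

Step 10
Reactants: 18 11-hydroxyeudesma-3,6-dien-8-one
Product: 19 3α,4α,11-trihydroxyeudesm-6-en-8-one
Conditions: OsO4 (2 mol %), N-methylmorpholine N-oxide, acetone/H2O, 25 °C
Reagents that add atoms: OsO4 O=[Os](=O)(=O)=O (catalytic oxygen carrier); N-methylmorpholine N-oxide C[N+]1([O-])CCOCC1; water O
Why: Upjohn dihydroxylation: OsO4 should attack the electron-rich trisubstituted C3=C4 alkene in preference to the hindered enone and from the α face, opposite the axial C10 methyl group, which sets C3 and C4 together as the 3α,4α-diol.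

Step 11
Reactants: 19 3α,4α,11-trihydroxyeudesm-6-en-8-one; 20 angelic acid [(2Z)-2-methylbut-2-enoic acid]
Product: 21 3α-angeloyloxy-4α,11-dihydroxyeudesm-6-en-8-one (CNP0261892.2)
Conditions: 20, 2,4,6-Cl3C6H2COCl, Et3N, toluene, 25 °C; then 19, toluene, 80 °C (no DMAP)
Reagents that add atoms: none
Why: Yamaguchi-type esterification through the mixed anhydride without a nucleophilic catalyst should acylate only the secondary 3α-hydroxyl (both tertiary alcohols are inert) and avoid Z to E isomerisation of the angelate.

**Compound list**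

1 | 3-methyl-2,5-dihydrothiophene 1,1-dioxide (3-methyl-3-sulfolene) | CC1=CCS(=O)(=O)C1 | starting material
2 | 2-(2-iodoethyl)-1,3-dioxolane | ICCC1OCCO1 | starting material
3 | 2-[2-(1,3-dioxolan-2-yl)ethyl]-3-methyl-2,5-dihydrothiophene 1,1-dioxide (racemic) | CC1=CCS(=O)(=O)C1CCC2OCCO2 | intermediate
4 | 3-(3-methyl-1,1-dioxo-2,5-dihydrothiophen-2-yl)propanal (racemic) | CC1=CCS(=O)(=O)C1CCC=O | intermediate
5 | ethyl 2-(bromomethyl)prop-2-enoate | C=C(CBr)C(=O)OCC | starting material
6 | ethyl (4S)-2-methylidene-6-(3-methyl-1,1-dioxo-2,5-dihydrothiophen-2-yl)-4-(trimethylsilyloxy)hexanoate (both epimers at the sulfolene carbon) | CCOC(=O)C(=C)C[C@H](CCC1C(C)=CCS1(=O)=O)O[Si](C)(C)C | intermediate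
7 | ethyl (4S)-4-hydroxy-2-methylidene-6-(3-methyl-1,1-dioxo-2,5-dihydrothiophen-2-yl)hexanoate (both epimers at the sulfolene carbon) | CCOC(=O)C(=C)C[C@H](CCC1C(C)=CCS1(=O)=O)O | intermediate
8 | (5S)-3-methylidene-5-[2-(3-methyl-1,1-dioxo-2,5-dihydrothiophen-2-yl)ethyl]oxolan-2-one (both epimers at the sulfolene carbon) | CC1=CCS(=O)(=O)C1CC[C@H]2CC(=C)C(=O)O2 | intermediate
9 | (5S)-3-methylidene-5-[(3E)-4-methylhexa-3,5-dien-1-yl]oxolan-2-one | C=C/C(C)=C/CC[C@H]1CC(=C)C(=O)O1 | intermediate
10 | 11,12,13-trinoreudesm-3-en-14,8β-olide (trans-fused, 5α-H; γ-lactone from C14 on C10 to the 8β-oxygen) | CC1=CCC[C@]23C[C@H](CC[C@@H]12)OC3=O | intermediate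
11 | 8β,14-epoxy-11,12,13-trinoreudesm-3-en-14-ol (lactol, anomer mixture) | CC1=CCC[C@]23C[C@H](CC[C@@H]12)OC3O | intermediate
12 | 8β-hydroxy-11,12,13-trinoreudesm-3-en-14-al hydrazone | CC1=CCC[C@]2(C=NN)C[C@@H](O)CC[C@@H]12 | intermediate
13 | 11,12,13-trinoreudesm-3-en-8β-ol | CC1=CCC[C@]2(C)C[C@@H](O)CC[C@@H]12 | intermediate
14 | 11,12,13-trinoreudesm-3-en-8-one [(4aR,8aR)-5,8a-dimethyl-3,4,4a,7,8,8a-hexahydronaphthalen-2(1H)-one] | CC1=CCC[C@]2(C)CC(=O)CC[C@@H]12 | intermediate
15 | 7-(phenylselanyl)-11,12,13-trinoreudesm-3-en-8-one (C7 epimers) | CC1=CCC[C@]2(C)CC(=O)C([Se]c3ccccc3)C[C@@H]12 | intermediate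
16 | 11-hydroxy-7-(phenylselanyl)eudesm-3-en-8-one (C7 epimers) | CC1=CCC[C@]2(C)CC(=O)C([Se]c3ccccc3)(C(C)(C)O)C[C@@H]12 | intermediate
17 | 11-hydroxy-7-(phenylseleninyl)eudesm-3-en-8-one (selenoxide of 16) | CC1=CCC[C@]2(C)CC(=O)C([Se](=O)c3ccccc3)(C(C)(C)O)C[C@@H]12 | intermediate
18 | 11-hydroxyeudesma-3,6-dien-8-one | CC1=CCC[C@]2(C)CC(=O)C(C(C)(C)O)=C[C@@H]12 | intermediate
19 | 3α,4α,11-trihydroxyeudesm-6-en-8-one | O[C@@H]1CC[C@]2(C)CC(=O)C(C(C)(C)O)=C[C@H]2[C@]1(C)O | intermediate
20 | angelic acid [(2Z)-2-methylbut-2-enoic acid] | C/C=C(/C)C(=O)O | starting material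
21 | 3α-angeloyloxy-4α,11-dihydroxyeudesm-6-en-8-one (CNP0261892.2) | C/C=C(/C)C(=O)O[C@@H]1CC[C@]2(C)CC(=O)C(C(C)(C)O)=C[C@H]2[C@]1(C)O | target

**Step count and risks**

Total step count: 11. Longest linear sequence: 11 steps (from 1 and 2 to 21).

Steps most likely to fail:

Step 4. The cycloaddition may show too little endo preference, so that the cis-fused adduct competes, or the methylene lactone may polymerise before it cyclises. The fallback gives up the lactone tether for an open-chain, Lewis-acid-promoted cycloaddition of a 2-substituted acrolein; it sets out from 4 and comes back at 14. The chromium-catalysed allylation of 4 with 5 is run with the antipodal ligand and Et3SiCl and worked up under neutral conditions to give ethyl (4R)-2-methylidene-6-(3-methyl-1,1-dioxo-2,5-dihydrothiophen-2-yl)-4-(triethylsilyloxy)hexanoate F1. The opposite C8 configuration is needed because the silyloxy group now sits equatorial on the forming ring B instead of bridging to C14. Reduction with i-Bu2AlH gives the allylic alcohol (4R)-2-methylidene-6-(3-methyl-1,1-dioxo-2,5-dihydrothiophen-2-yl)-4-(triethylsilyloxy)hexan-1-ol F2, and MnO2 oxidises it to (4R)-2-methylidene-6-(3-methyl-1,1-dioxo-2,5-dihydrothiophen-2-yl)-4-(triethylsilyloxy)hexanal F3. Heating in toluene at 110 °C releases (4R,7E)-8-methyl-2-methylidene-4-(triethylsilyloxy)deca-7,9-dienal F4. Me2AlCl in CH2Cl2 at −78 °C should then promote the Diels–Alder reaction through a chair-like tether with the silyloxy group equatorial and the formyl group endo, giving trans-fused 8α-(triethylsilyloxy)-11,12,13-trinoreudesm-3-en-14-al F5. Wolff–Kishner reduction, under whose hot basic conditions the silyl ether should also be cleaved, gives 11,12,13-trinoreudesm-3-en-8α-ol F6, and Dess–Martin oxidation returns to 14.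

Step 9. The hindered, selenium-stabilised enolate may add to acetone only reversibly (retro-aldol on warming), or enolisation may be incomplete. The fallback reverses the order of carbon–carbon bond formation and dehydrogenation; it sets out from 14 and comes back at 18. The lithium enolate of 14 (LiN(i-Pr)2, THF, −78 °C) is added to acetone to give 11-hydroxyeudesm-3-en-8-one F7 as a C7 epimer mixture. Dehydrogenation with IBX in DMSO should then give 18, because with C10 quaternary the only possible enone is the C6=C7 one.

Step 11. The hindered axial 3α-hydroxyl may acylate slowly, and forcing conditions may isomerise the angelate to the tiglate. The fallback builds the (Z)-alkene on the ester instead of transferring it; it sets out from 19 and comes back at 21. Acylation of 19 with 2-[bis(2,2,2-trifluoroethoxy)phosphoryl]propanoic acid (DCC, DMAP, CH2Cl2) gives 3α-{2-[bis(2,2,2-trifluoroethoxy)phosphoryl]propanoyloxy}-4α,11-dihydroxyeudesm-6-en-8-one F8. Still–Gennari olefination with acetaldehyde (KN(SiMe3)2, 18-crown-6, THF, −78 °C) should then give the (Z)-2-methylbut-2-enoate 21 directly.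

**Further compounds**

F1 | step 4 | ethyl (4R)-2-methylidene-6-(3-methyl-1,1-dioxo-2,5-dihydrothiophen-2-yl)-4-(triethylsilyloxy)hexanoate | CCOC(=O)C(=C)C[C@@H](CCC1C(C)=CCS1(=O)=O)O[Si](CC)(CC)CC
F2 | step 4 | (4R)-2-methylidene-6-(3-methyl-1,1-dioxo-2,5-dihydrothiophen-2-yl)-4-(triethylsilyloxy)hexan-1-ol | OCC(=C)C[C@@H](CCC1C(C)=CCS1(=O)=O)O[Si](CC)(CC)CC
F3 | step 4 | (4R)-2-methylidene-6-(3-methyl-1,1-dioxo-2,5-dihydrothiophen-2-yl)-4-(triethylsilyloxy)hexanal | O=CC(=C)C[C@@H](CCC1C(C)=CCS1(=O)=O)O[Si](CC)(CC)CC
F4 | step 4 | (4R,7E)-8-methyl-2-methylidene-4-(triethylsilyloxy)deca-7,9-dienal | O=CC(=C)C[C@@H](CC/C=C(C)/C=C)O[Si](CC)(CC)CC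
F5 | step 4 | 8α-(triethylsilyloxy)-11,12,13-trinoreudesm-3-en-14-al | CC1=CCC[C@]2(C=O)C[C@H](O[Si](CC)(CC)CC)CC[C@@H]12
F6 | step 4 | 11,12,13-trinoreudesm-3-en-8α-ol | CC1=CCC[C@]2(C)C[C@H](O)CC[C@@H]12
F7 | step 9 | 11-hydroxyeudesm-3-en-8-one (C7 epimers) | CC1=CCC[C@]2(C)CC(=O)C(C(C)(C)O)C[C@@H]12
F8 | step 11 | 3α-{2-[bis(2,2,2-trifluoroethoxy)phosphoryl]propanoyloxy}-4α,11-dihydroxyeudesm-6-en-8-one | CC(C(=O)O[C@@H]1CC[C@]2(C)CC(=O)C(C(C)(C)O)=C[C@H]2[C@]1(C)O)P(=O)(OCC(F)(F)F)OCC(F)(F)F
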